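**Retrosynthetic overview** (chromene numbering; ring A = benzo ring, ring B = pyran, ring C = 4-hydroxyphenyl)
Feature: ring A is a resorcinol, with O1 on C8a meta to the prenyloxy oxygen on C7. C4a sits between C8a and the chain-bearing C5 and carries C4, which is the pattern of a 6-alkyl-2,4-dihydroxybenzoate whose carboxyl carbon is C4.
Late disconnections: the ring C silyl ether; ring B (C3–C4 and O1–C2) from a salicylaldehyde and a 2-methylprop-1-enylboron reagent via an ortho-quinone methide; the aldehyde from the ester; the O7–prenyl bond.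
Ring A: the C4a–C5 bond comes from the intramolecular aldol (chain C2 onto chain C7) of a linear methyl 3,5,7-trioxononanoate that already carries the CH2CH2 bridge and ring C.
Chain: the C6–C7 bond comes from the trianion of methyl 3,5-dioxohexanoate (made from dehydroacetic acid) and the Weinreb amide of O-silylated phloretic acid.
Ring order: ring C is bought, ring A closes in step 5, ring B closes in step 9.

Key step: step 5

Remark on the chemistry: the target has no stereocentre, and its C3=C4 ring alkene can only be cis, so no stereocontrol is needed. The stereocentres of the transient intermediates in steps 5 and 9 arise as mixtures and are erased in the same flask. Polyketo compounds are drawn in their keto forms although they are largely enolised.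

**Step 1**
Reactants: 1 phloretic acid
Product: 2 3-(4-hydroxyphenyl)-N-methoxy-N-methylpropanamide
Conditions: MeNH(OMe)·HCl (1.2 equiv), EDC·HCl (1.2 equiv), N-methylmorpholine (2.5 equiv), CH2Cl2–DMF 9:1, 0 → 23 °C
Reagents that add atoms: N,O-dimethylhydroxylamine hydrochloride, CNOC.Cl
Why: Carbodiimide amide coupling (Weinreb amide formation), in which the amine far outruns the free phenol at the O-acylisourea and any aryl ester formed in passing is aminolysed, so the phenol needs no protection here.

**Step 2**
Reactants: 2 3-(4-hydroxyphenyl)-N-methoxy-N-methylpropanamide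
Product: 3 N-methoxy-N-methyl-3-[4-(triisopropylsilyloxy)phenyl]propanamide
Conditions: iPr3SiCl (1.2 equiv), imidazole (2.5 equiv), DMF, 23 °C
Reagents that add atoms: triisopropylsilyl chloride, CC(C)[Si](Cl)(C(C)C)C(C)C
Why: Imidazole-promoted O-silylation of a phenol, with the bulky aryl triisopropylsilyl ether chosen because it should withstand amide bases, carbonate, aluminium hydride and 90 °C yet fall to fluoride at the end.

**Step 3**
Reactants: 4 dehydroacetic acid
Product: 6 methyl 3,5-dioxohexanoate, via methyl 2-acetyl-3,5-dioxohexanoate 5 (not isolated)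
Conditions: Mg(OMe)2 (2 equiv), MeOH, reflux; then cold 2 M HCl; distillation
Reagents that add atoms: methanol, CO (delivered as Mg(OMe)2, [Mg+2].[O-]C.[O-]C)
Why: Methanolysis of the pyranone lactone followed by retro-Claisen deacetylation of the triacylmethane 5, where magnesium chelation of the 3,5-dioxo ester chain should direct cleavage to the branching acetyl group.

**Step 4**
Reactants: 6 methyl 3,5-dioxohexanoate; 3 N-methoxy-N-methyl-3-[4-(triisopropylsilyloxy)phenyl]propanamide
Product: 8 methyl 3,5,7-trioxo-9-[4-(triisopropylsilyloxy)phenyl]nonanoate, via trilithium trianion 7 (not isolated)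
Conditions: 6 (1.5 equiv), LiN(iPr)2 (4.6 equiv), THF, −78 → 0 °C; then 3 (1.0 equiv), −78 → −20 °C; poured into cold 1 M HCl (pH 3–4); carried on after a short silica filtration
Reagents that add atoms: lithium diisopropylamide LiN(iPr)2, [Li+].CC(C)[N-]C(C)C (its lithium sits only in intermediate 7; none of its atoms stays in 8)
Why: Claisen-type acylation of a β-polycarbonyl polyanion, in which the last-formed and least stabilised terminal CH2 carbanion is the nucleophilic site and the Weinreb amide holds the adduct as a lithium chelate until the quench, so neither a second addition nor proton transfer from the product to unreacted trianion should occur.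

**Step 5**
Reactants: 8 methyl 3,5,7-trioxo-9-[4-(triisopropylsilyloxy)phenyl]nonanoate
Product: 10 methyl 2,4-dihydroxy-6-{2-[4-(triisopropylsilyloxy)phenyl]ethyl}benzoate, via cyclic aldol adduct 9 (not isolated)
Conditions: 0.05 M aq. Na2B4O7 (pH 9.2)–THF–MeOH, 23 °C; then 1 M HCl to pH 3
Reagents that add atoms: none
Why: This is a biomimetic intramolecular aldol condensation with aromatisation, the known way from 3,5,7-triketo esters to orsellinate-type resorcylates. At pH about 9 the tetraketide is a mobile set of mono-enolates; the C4 and C6 carbanions are the more abundant, but on a ketone they could only close four-membered rings, so the productive event is addition of the doubly activated C2 carbon to the C7 ketone, which forms the C4a–C5 bond (chromene numbering) and gives aldol 9. Ring A therefore closes in a 6-(enolexo)-exo-trig mode (6-(enolendo)-exo-trig if the enolate is drawn towards C3), and both modes are allowed. E1cB loss of water from 9 and enolisation of the C3 and C5 ketones make the closure irreversible and drain the reversible aldol towards arene 10, erasing the two stereocentres of 9 so that none remains. The selectivity needed is that of closure mode: attack of C6 on the ester carbon needs strong base that turns the C7 ketone into an enolate, lactonisation of the C5 enol oxygen onto the ester needs acid, heat or a free carboxylic acid, and attack of C8 on C3 needs deprotonation at a singly activated carbon, so a weak aqueous base at 23 °C and a ketone more electrophilic than the conjugated ester should secure the aldol mode. The aryl silyl ether and the methyl ester should survive this pH.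

**Step 6**
Reactants: 10 methyl 2,4-dihydroxy-6-{2-[4-(triisopropylsilyloxy)phenyl]ethyl}benzoate; 11 prenyl bromide
Product: 12 methyl 2-hydroxy-4-(3-methylbut-2-enyloxy)-6-{2-[4-(triisopropylsilyloxy)phenyl]ethyl}benzoate
Conditions: 11 (1.1 equiv), K2CO3 (1.5 equiv), acetone, 23 → 45 °C
Reagents that add atoms: prenyl bromide (11), CC(C)=CCBr
Why: Williamson ether synthesis, in which the 4-hydroxyl para to the ester is the more acidic and unhindered phenol while the 2-hydroxyl is hydrogen-bonded to the ester carbonyl and ring C is silylated, so one equivalent of the allylic bromide should alkylate O7 (chromene numbering) only.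

**Step 7**
Reactants: 12 methyl 2-hydroxy-4-(3-methylbut-2-enyloxy)-6-{2-[4-(triisopropylsilyloxy)phenyl]ethyl}benzoate
Product: 13 2-(hydroxymethyl)-5-(3-methylbut-2-enyloxy)-3-{2-[4-(triisopropylsilyloxy)phenyl]ethyl}phenol
Conditions: iBu2AlH (3.5 equiv), CH2Cl2, −78 → −10 °C; aq. KNaC4H4O6 (potassium sodium tartrate) work-up
Reagents that add atoms: none
Why: Hydride reduction of an ester to the primary alcohol, in which the aluminium phenoxide formed first chelates and activates the hindered ester carbonyl, and a temperature below 0 °C should keep the benzylic aluminium alkoxide from ionising, so reduction stops at the alcohol with the prenyl ether and aryl silyl ether untouched.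

**Step 8**
Reactants: 13 2-(hydroxymethyl)-5-(3-methylbut-2-enyloxy)-3-{2-[4-(triisopropylsilyloxy)phenyl]ethyl}phenol
Product: 14 2-hydroxy-4-(3-methylbut-2-enyloxy)-6-{2-[4-(triisopropylsilyloxy)phenyl]ethyl}benzaldehyde
Conditions: activated MnO2 (15 equiv), CH2Cl2, 23 °C
Reagents that add atoms: none
Why: Heterogeneous MnO2 oxidation selective for the benzylic alcohol, which should stop at the internally hydrogen-bonded salicylaldehyde and leave the isolated alkene and the silyl ether alone.

**Step 9**
Reactants: 14 2-hydroxy-4-(3-methylbut-2-enyloxy)-6-{2-[4-(triisopropylsilyloxy)phenyl]ethyl}benzaldehyde; 15 2-methylprop-1-enylboronic acid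
Product: 18 2,2-dimethyl-7-(3-methylbut-2-enyloxy)-5-{2-[4-(triisopropylsilyloxy)phenyl]ethyl}-2H-chromene, via Petasis allylic amine 16 (not isolated), via ortho-quinone methide 17 (not isolated)
Conditions: 15 (1.5 equiv), Bn2NH (0.3 equiv), 1,4-dioxane, 90 °C
Reagents that add atoms: 2-methylprop-1-enylboronic acid (15), CC(C)=CB(O)O; dibenzylamine, C(NCc1ccccc1)c1ccccc1 (held only in intermediate 16 and released again)
Why: Amine-catalysed Petasis borono-Mannich reaction followed by amine loss and oxa-6π electrocyclisation, in which the ortho phenol binds the boronic acid as an ate complex and delivers the alkenyl group to the iminium carbon (C3–C4 bond), heat expels dibenzylamine from 16, and ring closure of 17 makes O1–C2 and restores the aromaticity of ring A well below the temperature of an aryl prenyl ether Claisen rearrangement.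

**Step 10**
Reactants: 18 2,2-dimethyl-7-(3-methylbut-2-enyloxy)-5-{2-[4-(triisopropylsilyloxy)phenyl]ethyl}-2H-chromene
Product: 19 4-{2-[2,2-dimethyl-7-(3-methylbut-2-enyloxy)-2H-chromen-5-yl]ethyl}phenol (target)
Conditions: Bu4NF (1.2 equiv), AcOH (1.2 equiv), THF, 0 °C
Reagents that add atoms: none
Why: Fluoride-induced desilylation of an aryl silyl ether driven by Si–F bond formation, buffered with acetic acid so that the phenol is released directly and the chromene and prenyl ether are left alone.

**Compound list**
1 | phloretic acid, 3-(4-hydroxyphenyl)propanoic acid | OC(=O)CCc1ccc(O)cc1 | starting material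
2 | 3-(4-hydroxyphenyl)-N-methoxy-N-methylpropanamide | CON(C)C(=O)CCc1ccc(O)cc1 | intermediate
3 | N-methoxy-N-methyl-3-[4-(triisopropylsilyloxy)phenyl]propanamide | CON(C)C(=O)CCc1ccc(O[Si](C(C)C)(C(C)C)C(C)C)cc1 | intermediate
4 | dehydroacetic acid, 3-acetyl-4-hydroxy-6-methyl-2H-pyran-2-one | CC(=O)C1=C(O)C=C(C)OC1=O | starting material
5 | methyl 2-acetyl-3,5-dioxohexanoate (not isolated) | COC(=O)C(C(C)=O)C(=O)CC(C)=O | intermediate
6 | methyl 3,5-dioxohexanoate | COC(=O)CC(=O)CC(C)=O | intermediate
7 | trilithium trianion of methyl 3,5-dioxohexanoate (not isolated) | [Li+].[Li+].[Li+].COC([O-])=CC([O-])=CC([O-])=C | intermediate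
8 | methyl 3,5,7-trioxo-9-[4-(triisopropylsilyloxy)phenyl]nonanoate | COC(=O)CC(=O)CC(=O)CC(=O)CCc1ccc(O[Si](C(C)C)(C(C)C)C(C)C)cc1 | intermediate
9 | methyl 2-hydroxy-4,6-dioxo-2-{2-[4-(triisopropylsilyloxy)phenyl]ethyl}cyclohexane-1-carboxylate (mixture of stereoisomers, not isolated) | COC(=O)C1C(=O)CC(=O)CC1(O)CCc1ccc(O[Si](C(C)C)(C(C)C)C(C)C)cc1 | intermediate
10 | methyl 2,4-dihydroxy-6-{2-[4-(triisopropylsilyloxy)phenyl]ethyl}benzoate | COC(=O)c1c(O)cc(O)cc1CCc1ccc(O[Si](C(C)C)(C(C)C)C(C)C)cc1 | intermediate
11 | prenyl bromide, 1-bromo-3-methylbut-2-ene | CC(C)=CCBr | starting material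
12 | methyl 2-hydroxy-4-(3-methylbut-2-enyloxy)-6-{2-[4-(triisopropylsilyloxy)phenyl]ethyl}benzoate | COC(=O)c1c(O)cc(OCC=C(C)C)cc1CCc1ccc(O[Si](C(C)C)(C(C)C)C(C)C)cc1 | intermediate
13 | 2-(hydroxymethyl)-5-(3-methylbut-2-enyloxy)-3-{2-[4-(triisopropylsilyloxy)phenyl]ethyl}phenol | OCc1c(O)cc(OCC=C(C)C)cc1CCc1ccc(O[Si](C(C)C)(C(C)C)C(C)C)cc1 | intermediate
14 | 2-hydroxy-4-(3-methylbut-2-enyloxy)-6-{2-[4-(triisopropylsilyloxy)phenyl]ethyl}benzaldehyde | O=Cc1c(O)cc(OCC=C(C)C)cc1CCc1ccc(O[Si](C(C)C)(C(C)C)C(C)C)cc1 | intermediate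
15 | 2-methylprop-1-enylboronic acid | CC(C)=CB(O)O | starting material
16 | 2-[1-(dibenzylamino)-3-methylbut-2-enyl]-5-(3-methylbut-2-enyloxy)-3-{2-[4-(triisopropylsilyloxy)phenyl]ethyl}phenol (racemic, not isolated) | CC(C)=CC(N(Cc1ccccc1)Cc1ccccc1)c1c(O)cc(OCC=C(C)C)cc1CCc1ccc(O[Si](C(C)C)(C(C)C)C(C)C)cc1 | intermediate
17 | (6Z)-6-(3-methylbut-2-enylidene)-3-(3-methylbut-2-enyloxy)-5-{2-[4-(triisopropylsilyloxy)phenyl]ethyl}cyclohexa-2,4-dien-1-one (geometry that cyclises, not isolated) | CC(C)=C/C=C1\C(=O)C=C(OCC=C(C)C)C=C1CCc1ccc(O[Si](C(C)C)(C(C)C)C(C)C)cc1 | intermediate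
18 | 2,2-dimethyl-7-(3-methylbut-2-enyloxy)-5-{2-[4-(triisopropylsilyloxy)phenyl]ethyl}-2H-chromene | CC(C)=CCOc1cc(CCc2ccc(O[Si](C(C)C)(C(C)C)C(C)C)cc2)c2c(c1)OC(C)(C)C=C2 | intermediate
19 | 4-{2-[2,2-dimethyl-7-(3-methylbut-2-enyloxy)-2H-chromen-5-yl]ethyl}phenol | CC(C)=CCOc1cc(CCc2ccc(O)cc2)c2c(c1)OC(C)(C)C=C2 | target

**Total step count:** 10
**Longest linear sequence:** 9 steps (from 1 through steps 1, 2 and 4–10). The branch from 4 joins at step 4.

**Steps most likely to fail**

Step 5. The labile open-chain tetraketide may close in the wrong mode. The C6 carbon can attack the ester carbon, or the C5 enol oxygen can lactonise onto it. The chain may also break by retro-Claisen scission while it is handled.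
- The fallback sets out from 3 and comes back at 14. It locks the ester end of the chain in a dioxinone, so neither wrong mode has an ester to attack.
- Commercial 2,2,6-trimethyl-4H-1,3-dioxin-4-one is deprotonated at its 6-methyl group (LiN(SiMe3)2, THF, −78 °C) and acetylated with acetyl chloride to 2,2-dimethyl-6-(2-oxopropyl)-4H-1,3-dioxin-4-one F1.
- The dianion of F1 (LiN(iPr)2, 2.1 equiv, THF, −78 °C) is acylated at its methyl terminus by 3 to give 1-(2,2-dimethyl-4-oxo-4H-1,3-dioxin-6-yl)-6-[4-(triisopropylsilyloxy)phenyl]hexane-2,4-dione F2.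
- Et3N in CH2Cl2 at 23 °C closes the same C4a–C5 bond through the dioxinone dienolate. This aromatises to 7-hydroxy-2,2-dimethyl-5-{2-[4-(triisopropylsilyloxy)phenyl]ethyl}-4H-1,3-benzodioxin-4-one F3, in which only the future O7 is free.
- Alkylation with 11 and K2CO3 in acetone gives 2,2-dimethyl-7-(3-methylbut-2-enyloxy)-5-{2-[4-(triisopropylsilyloxy)phenyl]ethyl}-4H-1,3-benzodioxin-4-one F4.
- iBu2AlH (1.2 equiv, CH2Cl2, −78 °C) reduces the lactone carbonyl once, and the hemiacetal falls apart on work-up to salicylaldehyde 14.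
- This detour also bypasses steps 4, 7 and 8.

Step 7. Reduction may run past the alcohol stage. The ortho phenoxide and the para alkoxy group can push out the benzylic aluminium alkoxide, after which a further hydride adds. At the low temperature needed to prevent this, the hindered ester may instead be reduced incompletely.
- The fallback sets out from 12 and comes back at 14. It caps the phenol oxygen so that no phenoxide can assist ionisation and a stronger hydride can be used.
- MeOCH2Cl and iPr2NEt (CH2Cl2, 40 °C) give methyl 2-(methoxymethoxy)-4-(3-methylbut-2-enyloxy)-6-{2-[4-(triisopropylsilyloxy)phenyl]ethyl}benzoate F5.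
- LiAlH4 (THF, 0 → 23 °C) gives [2-(methoxymethoxy)-4-(3-methylbut-2-enyloxy)-6-{2-[4-(triisopropylsilyloxy)phenyl]ethyl}phenyl]methanol F6.
- MnO2 (CH2Cl2) gives 2-(methoxymethoxy)-4-(3-methylbut-2-enyloxy)-6-{2-[4-(triisopropylsilyloxy)phenyl]ethyl}benzaldehyde F7.
- The acetal is removed under nearly neutral conditions (Me3SiOTf, 2,2'-bipyridyl, CH2Cl2, 0 °C; then water), which spare the prenyl ether and the silyl ether and give 14.

Step 9. Iminium formation with the bulky amine may be slow at an aldehyde flanked by two ortho substituents. Protodeboronation of the alkenylboronic acid at 90 °C could then overtake alkenyl transfer.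
- The fallback sets out from 14 and comes back at 18. It replaces the boron/amine relay with a direct carbanion addition.
- Me2C=CHMgBr (2.5 equiv, THF, −78 → 0 °C) adds to the aldehyde of the magnesium phenoxide to give 2-(1-hydroxy-3-methylbut-2-enyl)-5-(3-methylbut-2-enyloxy)-3-{2-[4-(triisopropylsilyloxy)phenyl]ethyl}phenol F8.
- Warming F8 in toluene at 80 °C with a trace of pyridinium p-toluenesulfonate removes water to give the same ortho-quinone methide 17, which electrocyclises to 18.

**Further compounds**
F1 | step 5 | 2,2-dimethyl-6-(2-oxopropyl)-4H-1,3-dioxin-4-one | CC(=O)CC1=CC(=O)OC(C)(C)O1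
F2 | step 5 | 1-(2,2-dimethyl-4-oxo-4H-1,3-dioxin-6-yl)-6-[4-(triisopropylsilyloxy)phenyl]hexane-2,4-dione | CC1(C)OC(=O)C=C(CC(=O)CC(=O)CCc2ccc(O[Si](C(C)C)(C(C)C)C(C)C)cc2)O1
F3 | step 5 | 7-hydroxy-2,2-dimethyl-5-{2-[4-(triisopropylsilyloxy)phenyl]ethyl}-4H-1,3-benzodioxin-4-one | CC1(C)OC(=O)c2c(CCc3ccc(O[Si](C(C)C)(C(C)C)C(C)C)cc3)cc(O)cc2O1
F4 | step 5 | 2,2-dimethyl-7-(3-methylbut-2-enyloxy)-5-{2-[4-(triisopropylsilyloxy)phenyl]ethyl}-4H-1,3-benzodioxin-4-one | CC(C)=CCOc1cc(CCc2ccc(O[Si](C(C)C)(C(C)C)C(C)C)cc2)c2C(=O)OC(C)(C)Oc2c1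
F5 | step 7 | methyl 2-(methoxymethoxy)-4-(3-methylbut-2-enyloxy)-6-{2-[4-(triisopropylsilyloxy)phenyl]ethyl}benzoate | COCOc1cc(OCC=C(C)C)cc(CCc2ccc(O[Si](C(C)C)(C(C)C)C(C)C)cc2)c1C(=O)OC
F6 | step 7 | [2-(methoxymethoxy)-4-(3-methylbut-2-enyloxy)-6-{2-[4-(triisopropylsilyloxy)phenyl]ethyl}phenyl]methanol | COCOc1cc(OCC=C(C)C)cc(CCc2ccc(O[Si](C(C)C)(C(C)C)C(C)C)cc2)c1CO
F7 | step 7 | 2-(methoxymethoxy)-4-(3-methylbut-2-enyloxy)-6-{2-[4-(triisopropylsilyloxy)phenyl]ethyl}benzaldehyde | COCOc1cc(OCC=C(C)C)cc(CCc2ccc(O[Si](C(C)C)(C(C)C)C(C)C)cc2)c1C=O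
F8 | step 9 | 2-(1-hydroxy-3-methylbut-2-enyl)-5-(3-methylbut-2-enyloxy)-3-{2-[4-(triisopropylsilyloxy)phenyl]ethyl}phenol (racemic) | CC(C)=CC(O)c1c(O)cc(OCC=C(C)C)cc1CCc1ccc(O[Si](C(C)C)(C(C)C)C(C)C)cc1
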